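The flask could not give more target than it had coupling partner, taking one partner for each target, so I counted turnovers of partner in fractions of the substrate charge.

in all of them: substrate 0.050 M
- spring: coupling partner 0.024 M; run made earlier
- autumn: coupling partner 0.095 M; run made earlier
- flask: coupling partner 0.0475 M; time 15 d

| run | time / d | substrate / % | target / % |
|---|---|---|---|
| spring | 3.00 | 35.0 | 40.7 |
| spring | 6.00 | 33.9 | 41.4 |
| spring | 10.0 | 35.1 | 41.8 |
| spring | 12.0 | 34.5 | 41.5 |
| spring | 15.0 | 36.7 | 42.1 |
| spring | 20.0 | 33.9 | 43.1 |
| autumn | 1.25 | 0.5 | 92.0 |
| autumn | 4.00 | 0.1 | 91.4 |
| autumn | 6.00 | 0 | 93.3 |
| autumn | 10.0 | 0.8 | 92.8 |
| autumn | 15.0 | 0 | 91.3 |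
| autumn | 20.0 | 1.1 | 92.4 |

(each reading ± 1 percentage point)

* why nothing more happens at 15 d, or that something still does (other conformer counts as not reacted) (the coupling partner has run out first / forward and back rates have come level / all of the substrate has reacted / it is still moving)
* part of the substrate that has turned into other species by 15 d (other conformer does not count)
* target at 15 d, in percent of the substrate charged

- in a conversion other conformer counts as not yet reacted
- the reaction counts as stopped when no species that holds the substrate changes by six tenths of a point or more over the second half of the time

1. Both earlier runs were flat from the first reading. The spring run, with partner at 0.480 of the substrate charge, averaged 41.8% target with 34.9% substrate standing. The autumn run, at 1.90, averaged 92.2% target.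
2. Upper bound: the flask's partner is 0.950 of the substrate charge. I did not expect less partner to beat the autumn surplus, so the top came down to 92.2%.
3. Lower bound: the flask's extra partner beyond the spring charge meets what the spring run left. Supposing it split in proportion between substrate and the unread rest, I set my floor at 69.9%, an estimate and not a strict limit.
4. Estimate: I read partner as the limiting reagent in the spring run, where 34.9% substrate stood in flat readings. Target per partner charged read 0.870 there. I called this the capture share, target made per partner charged when partner stops the flask. On the flask that gave 82.7%.

The forecast, close to my estimate and inside my bracket, said the coupling partner has run out first, with conversion 89% and target 82.5%, on the ground that “Spring therefore ran out of partner, not reached equilibrium.”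

The flask gave: the coupling partner has run out first, with 0% of it left, conversion 95.0% and target 81.1%, inside my bracket.

    substrate ⇌ other conformer (K = 0.480, k = 8.22 × 10⁻⁴ /min)
    substrate + coupling partner → target (k = 0.129 /M/min)
    coupling partner + other conformer → isomer of the product (k = 0.161 /M/min)

The flask's capture share came to 0.853, and the isomer of the product held 13.9%. At 0.0843 d in the flask, substrate went to target 4.1 times as fast as to other conformer, counting that step forward.

In a neighbour flask with 0.12 M partner, share times charge gave 2.09, past the whole substrate charge, so I took the autumn top, 92.2%. Computed, that neighbour flask gave target 94.3%, with 0% substrate and 58% of its partner left.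

(The runs are simulated for an exercise, noise included.)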